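The ten-membered carbocycle (germacrane numbering C1–C10) is disconnected at the sp2–sp3 junction between vinylic C1 of the trisubstituted (E)-C10=C1 alkene and the unfunctionalised C2 methylene. One palladium-catalysed intramolecular Negishi coupling joins an (E)-alkenyl iodide (C1) and a primary alkylzinc (C2) and closes the ring with retention of the alkene geometry, with the C9 tiglate and C14 ester already in place. The acyclic precursor comes from (S)-carvone, which supplies C5–C9, C11–C13 and the C7 stereocentre; a Still–Gennari olefination adds C2–C4/C15 and a catalytic iodo-aldol reaction adds C1/C10/C14 and sets C9. Sharpless epoxidation and allylic chlorination/acetate displacement finish the synthesis.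

Key step: step 18

Remark: germacrane numbering is used throughout (ring C1–C10, C11–C13 the isopropenyl-derived unit, C14 on C10, C15 on C4); carvone C1/C6/C5/C4/C3 become C5/C6/C7/C8/C9.
Remark: TBS = tert-butyldimethylsilyl, TBDPS = tert-butyldiphenylsilyl, TMS = trimethylsilyl, TES = triethylsilyl, tigloyl = (E)-2-methylbut-2-enoyl.
Assumption: the (R)-oxazaborolidinium catalyst of step 11 is taken to give the 9S carbinol; if its sense of induction on this aldehyde is opposite, its enantiomer is used and nothing else changes.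
Assumption: aldehyde acid 5 is drawn open-chain although it may rest as its cyclic lactol; this does not affect step 3.

Step 1
Reactants: 1 (S)-(+)-carvone
Product: 2 (1S,4S,6S)-1-methyl-4-(prop-1-en-2-yl)-7-oxabicyclo[4.1.0]heptan-2-one
Conditions: H2O2 (35% aq.), NaOH (cat.), MeOH, 0 °C
Reagents that add atoms: hydrogen peroxide, OO
Why: Weitz–Scheffer nucleophilic epoxidation attacks only the enone C=C (the isopropenyl group is inert) and closes anti to the C5 substituent; the two new centres are erased in step 2.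

Step 2
Reactants: 2 carvone oxide
Product: 5 (3S)-5-oxo-3-(prop-1-en-2-yl)pentanoic acid, via keto diol 3 (not isolated), via dioxo aldehyde 4 (not isolated)
Conditions: H5IO6 (2.5 equiv), THF/H2O (3:1), 0 °C→rt
Reagents that add atoms: water, O; orthoperiodic acid, OI(=O)(O)(O)(O)O
Why: Acidic epoxide hydrolysis followed by two Malaprade-type periodate cleavages (glycol, then α-diketone) should excise C2 and its methyl as acetic acid, leaving the ketone-side arm as CO2H and the alkene-side arm as CHO, with the future C7 untouched.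

Step 3
Reactants: 5 aldehyde acid
Product: 6 methyl (3S)-5,5-dimethoxy-3-(prop-1-en-2-yl)pentanoate
Conditions: HC(OMe)3, MeOH, TsOH·H2O (cat.), rt→40 °C
Reagents that add atoms: methanol, CO; trimethyl orthoformate, COC(OC)OC
Why: Fischer esterification and acetalisation run under the same acid catalysis with the orthoformate removing water, which fixes the order in which the two arms are unmasked later.

Step 4
Reactants: 6 acetal ester
Product: 7 (3R)-5,5-dimethoxy-3-(prop-1-en-2-yl)pentanal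
Conditions: DIBAL-H (1.05 equiv), CH2Cl2, −78 °C; MeOH, Rochelle salt
Reagents that add atoms: none
Why: Low-temperature DIBAL-H half-reduction of the only ester stops at the tetrahedral aluminate, which gives the aldehyde on work-up; the acetal is inert.

Step 5
Reactants: 8 methyl bis(2,2,2-trifluoroethyl)phosphonoacetate; 9 tert-butyl(2-iodoethoxy)dimethylsilane
Product: 10 methyl 2-[bis(2,2,2-trifluoroethoxy)phosphoryl]-4-(TBS-oxy)butanoate
Conditions: NaH, DMF, 0 °C; then 9, rt→50 °C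
Reagents that add atoms: none
Why: C-alkylation (SN2) of the sodium phosphonoacetate carbanion by the primary iodide gives the α-substituted Still–Gennari reagent.

Step 6
Reactants: 7 aldehyde; 10 phosphonate
Product: 11 methyl (2Z,5R)-2-[2-(TBS-oxy)ethyl]-7,7-dimethoxy-5-(prop-1-en-2-yl)hept-2-enoate
Conditions: 10, KHMDS, 18-crown-6, THF, −78 °C; then 7
Reagents that add atoms: none
Why: Still–Gennari olefination, in which the electron-poor trifluoroethyl phosphonate collapses fast from the kinetically formed adduct, should give the (Z)-enoate with C6 cis to the ester carbon C15, the geometry that becomes ring-E at C4=C5.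

Step 7
Reactants: 11 (Z)-enoate
Product: 12 (2Z,5R)-2-[2-(TBS-oxy)ethyl]-7,7-dimethoxy-5-(prop-1-en-2-yl)hept-2-en-1-ol
Conditions: DIBAL-H (2.5 equiv), CH2Cl2, −78 °C
Reagents that add atoms: none
Why: DIBAL-H 1,2-reduction of the conjugated ester gives the allylic alcohol (C15–OH) with the alkene geometry retained.

Step 8
Reactants: 12 allylic alcohol
Product: 13 TBDPS ether of 12
Conditions: TBDPSCl, imidazole, CH2Cl2, 0 °C→rt
Reagents that add atoms: tert-butyl(chloro)diphenylsilane, CC(C)(C)[Si](Cl)(c1ccccc1)c1ccccc1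
Why: Silyl ether formation on the primary allylic alcohol; TBDPS is chosen because it survives the aqueous acid of step 9.

Step 9
Reactants: 13 bis-silyl ether acetal
Product: 14 (3R,5Z)-6-[(TBDPS-oxy)methyl]-8-hydroxy-3-(prop-1-en-2-yl)oct-5-enal
Conditions: aq. HCl (1 M), THF, 0 °C→rt
Reagents that add atoms: water, O
Why: Acid hydrolysis cleaves the dimethyl acetal and the primary TBS ether in one operation, while the far more acid-stable TBDPS ether stays.

Step 10
Reactants: 14 hydroxy aldehyde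
Product: 15 (3R,5Z)-6-[(TBDPS-oxy)methyl]-8-iodo-3-(prop-1-en-2-yl)oct-5-enal
Conditions: I2, PPh3, imidazole, CH2Cl2, 0 °C
Reagents that add atoms: iodine, II
Why: Appel-type iodination converts the primary alcohol into the C2 iodide by SN2 at the oxyphosphonium stage; the aldehyde is inert.

Step 11
Reactants: 15 iodo aldehyde; 16 methyl propiolate
Product: 19 methyl (2Z,3S,5R,7Z)-8-[(TBDPS-oxy)methyl]-3-hydroxy-10-iodo-2-(iodomethylidene)-5-(prop-1-en-2-yl)dec-7-enoate, via iodoallenyl silyl ketene acetal 17 (not isolated), via trimethylsilyl ether 18 (not isolated)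
Conditions: 16, TMSI, (R)-3,3-diphenyl-1-(o-tolyl)tetrahydro-1H,3H-pyrrolo[1,2-c][1,3,2]oxazaborole·HNTf2 (20 mol%), CH2Cl2, −78 °C; then aq. HCl (1 M), THF
Reagents that add atoms: iodotrimethylsilane, C[Si](C)(C)I
Why: Catalytic enantioselective three-component iodo-aldol (β-iodo Morita–Baylis–Hillman) reaction, in which TMSI adds to 16 to give allenolate 17 whose α-carbon attacks the oxazaborolidinium-bound aldehyde on the face left open by the catalyst (sets 9S, with C7 making any minor isomer a separable diastereomer) and kinetic anti addition places iodine trans to C9.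

Step 12
Reactants: 19 iodo-acrylate
Product: 20 (2E,3S,5R,7Z)-8-[(TBDPS-oxy)methyl]-10-iodo-2-(iodomethylidene)-5-(prop-1-en-2-yl)dec-7-ene-1,3-diol
Conditions: DIBAL-H (3.5 equiv), CH2Cl2, −78→−40 °C
Reagents that add atoms: none
Why: DIBAL-H 1,2-reduction of the acrylate ester gives the C14 alcohol; alkenyl and alkyl iodides are inert at this temperature.

Step 13
Reactants: 21 (R)-4-benzyl-3-propionyloxazolidin-2-one; 22 acetaldehyde
Product: 25 (4R)-4-benzyl-3-[(2R,3S)-3-hydroxy-2-methylbutanoyl]oxazolidin-2-one, via boron enolate 23 (not isolated), via boron aldolate 24 (not isolated)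
Conditions: Bu2BOTf, iPr2NEt, CH2Cl2, −78→0 °C; 22, −78→0 °C; pH 7 buffer, MeOH, H2O2
Reagents that add atoms: none
Why: Evans syn-aldol reaction, in which the (Z)-boron enolate reacts through a Zimmerman–Traxler chair on the face opposite the benzyl group, so the (R)-auxiliary should give the (2R,3S) syn adduct.

Step 14
Reactants: 25 aldol adduct
Product: 26 (4R)-4-benzyl-3-[(2R,3S)-3-(TBS-oxy)-2-methylbutanoyl]oxazolidin-2-one
Conditions: TBSOTf, 2,6-lutidine, CH2Cl2, 0 °C
Reagents that add atoms: tert-butyldimethylsilyl triflate, CC(C)(C)[Si](C)(C)OS(=O)(=O)C(F)(F)F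
Why: Silyl ether formation on the secondary alcohol blocks it for the later acylation.

Step 15
Reactants: 26 silylated imide
Product: 27 (2R,3S)-3-(TBS-oxy)-2-methylbutanoic acid
Conditions: LiOH, H2O2, THF/H2O, 0 °C; Na2SO3; aq. HCl
Reagents that add atoms: hydrogen peroxide (as lithium hydroperoxide), OO
Why: Lithium hydroperoxide cleaves the exocyclic imide carbonyl selectively (Evans auxiliary hydrolysis) without epimerising C2.

Step 16
Reactants: 20 diol; 27 acid
Product: 29 (2E,3S,5R,7Z)-8-[(TBDPS-oxy)methyl]-3-hydroxy-10-iodo-2-(iodomethylidene)-5-(prop-1-en-2-yl)dec-7-en-1-yl (2R,3S)-3-(TBS-oxy)-2-methylbutanoate, via acid chloride 28 (not isolated)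
Conditions: 27, 1-chloro-N,N,2-trimethylprop-1-en-1-amine, CH2Cl2, 0 °C; then 20, 2,4,6-collidine, CH2Cl2, −78→−40 °C
Reagents that add atoms: none
Why: Low-temperature acylation with an acid chloride and a hindered pyridine base should esterify the unhindered primary allylic C14 hydroxyl much faster than the secondary C9 hydroxyl, and the neutral chloroenamine avoids epimerising 28.

Step 17
Reactants: 29 mono-ester; 30 tigloyl chloride
Product: 31 (2E,3S,5R,7Z)-8-[(TBDPS-oxy)methyl]-10-iodo-2-(iodomethylidene)-5-(prop-1-en-2-yl)-3-(tigloyloxy)dec-7-en-1-yl (2R,3S)-3-(TBS-oxy)-2-methylbutanoate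
Conditions: 30, pyridine, DMAP (cat.), CH2Cl2, 0 °C
Reagents that add atoms: none
Why: DMAP-catalysed acylation of the remaining secondary allylic alcohol through the acylpyridinium ion; C9 keeps its configuration (O-acylation) and the tiglate stays E.

Step 18
Reactants: 31 diiodide
Product: 33 (7R,9S)-15-(TBDPS-oxy)-9-(tigloyloxy)germacra-1(10)E,4Z,11(13)-trien-14-yl (2R,3S)-3-(TBS-oxy)-2-methylbutanoate, via alkylzinc iodide 32 (not isolated)
Conditions: Zn dust (activated with BrCH2CH2Br, TMSCl), THF, 30 °C; then syringe-pump addition to Pd(OAc)2 (10 mol%), 2-dicyclohexylphosphino-2',6'-dimethoxybiphenyl (20 mol%), THF (2 mM), 40 °C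
Reagents that add atoms: none
Why: Zinc dust inserts only into the primary C2–I bond (alkenyl C–I is inert in THF) to give 32; zerovalent palladium formed in situ then adds oxidatively to the C1–I bond with retention, intramolecular transmetalation gives an eleven-membered alkyl(alkenyl)palladacycle, and reductive elimination forms C1–C2. The closest known reaction type is the Negishi alkyl–alkenyl cross-coupling, used here intramolecularly. The ten-membered carbocycle closes with the alkenyl terminus C1 joined to the homoallylic methylene C2, so that both trisubstituted alkenes end up endocyclic. No stereocentre is created: the (E)-C10=C1 geometry set in step 11 is carried through with retention, and C7 and C9 are untouched. The step needs oxidative addition at C(sp2)–I to outrun ionisation of the two allylic ester C–O bonds (iodide insertion is far faster, helped by the bulky biarylphosphine at 40 °C), cyclisation to outrun oligomerisation (slow addition at high dilution) and reductive elimination to outrun β-hydride elimination (same ligand). The two preformed trisubstituted alkenes and the C7 branch restrict the tether and ease closure.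

Step 19
Reactants: 33 macrocycle
Product: 34 (7R,9S)-15-hydroxy-9-(tigloyloxy)germacra-1(10)E,4Z,11(13)-trien-14-yl (2R,3S)-3-hydroxy-2-methylbutanoate
Conditions: HF·pyridine, pyridine, THF, 0 °C→rt
Reagents that add atoms: none
Why: Fluoride-driven desilylation removes both silyl ethers; esters and alkenes are inert to pyridine-buffered HF.

Step 20
Reactants: 34 diol
Product: 35 (4S,5R,7S,9S)-4,5-epoxy-15-hydroxy-9-(tigloyloxy)germacra-1(10)E,11(13)-dien-14-yl (2R,3S)-3-hydroxy-2-methylbutanoate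
Conditions: Ti(OiPr)4 (20 mol%), L-(+)-diethyl tartrate (24 mol%), t-BuOOH (decane), 4 Å MS, CH2Cl2, −20 °C
Reagents that add atoms: tert-butyl hydroperoxide, CC(C)(C)OO
Why: Katsuki–Sharpless asymmetric epoxidation, in which the titanium tartrate complex binds the C15 allylic alcohol and delivers oxygen only to C4=C5, L-(+)-tartrate being the antipode predicted to give (4S,5R); the other alkenes lack a free allylic hydroxyl.

Step 21
Reactants: 35 epoxy alcohol
Product: 36 (4S,5R,7S,9S)-12-chloro-4,5-epoxy-15-hydroxy-9-(tigloyloxy)germacra-1(10)E,11(13)-dien-14-yl (2R,3S)-3-hydroxy-2-methylbutanoate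
Conditions: NaOCl (aq.), CeCl3·7H2O, CH2Cl2/H2O, 0 °C
Reagents that add atoms: sodium hypochlorite, [Na+].[O-]Cl
Why: Ene-type allylic chlorination by hypochlorous acid should attack the isopropenyl group, the only electron-rich alkene left, with loss of a methyl proton to give the 2-(chloromethyl)allyl unit; the C10=C1 and tiglate alkenes are deactivated by acyloxy and carbonyl groups.

Step 22
Reactants: 36 allylic chloride
Product: 37 CNP0316239.1
Conditions: CsOAc, DMF, rt
Reagents that add atoms: caesium acetate, CC(=O)[O-].[Cs+]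
Why: SN2 displacement of the primary allylic chloride by acetate installs the C12 acetate without touching the epoxide or the other esters.

Compound list
1 | (S)-(+)-carvone, (5S)-2-methyl-5-(prop-1-en-2-yl)cyclohex-2-en-1-one | C=C(C)[C@@H]1CC(=O)C(C)=CC1 | starting material
2 | (1S,4S,6S)-1-methyl-4-(prop-1-en-2-yl)-7-oxabicyclo[4.1.0]heptan-2-one (epoxide anti to isopropenyl) | C=C(C)[C@@H]1CC(=O)[C@@]2(C)O[C@H]2C1 | intermediate
3 | (5S)-2,3-dihydroxy-2-methyl-5-(prop-1-en-2-yl)cyclohexan-1-one (trans-diol from epoxide opening) | C=C(C)[C@@H]1CC(=O)[C@@](C)(O)[C@H](O)C1 | intermediate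
4 | (3S)-5,6-dioxo-3-(prop-1-en-2-yl)heptanal | C=C(C)[C@H](CC(=O)C(C)=O)CC=O | intermediate
5 | (3S)-5-oxo-3-(prop-1-en-2-yl)pentanoic acid | C=C(C)[C@H](CC(=O)O)CC=O | intermediate
6 | methyl (3S)-5,5-dimethoxy-3-(prop-1-en-2-yl)pentanoate | C=C(C)[C@H](CC(=O)OC)CC(OC)OC | intermediate
7 | (3R)-5,5-dimethoxy-3-(prop-1-en-2-yl)pentanal | C=C(C)[C@H](CC=O)CC(OC)OC | intermediate
8 | methyl 2-[bis(2,2,2-trifluoroethoxy)phosphoryl]acetate | COC(=O)CP(=O)(OCC(F)(F)F)OCC(F)(F)F | starting material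
9 | tert-butyl(2-iodoethoxy)dimethylsilane | CC(C)(C)[Si](C)(C)OCCI | starting material
10 | methyl 2-[bis(2,2,2-trifluoroethoxy)phosphoryl]-4-[(tert-butyldimethylsilyl)oxy]butanoate (racemic) | COC(=O)C(CCO[Si](C)(C)C(C)(C)C)P(=O)(OCC(F)(F)F)OCC(F)(F)F | intermediate
11 | methyl (2Z,5R)-2-{2-[(tert-butyldimethylsilyl)oxy]ethyl}-7,7-dimethoxy-5-(prop-1-en-2-yl)hept-2-enoate | C=C(C)[C@H](C/C=C(/CCO[Si](C)(C)C(C)(C)C)C(=O)OC)CC(OC)OC | intermediate
12 | (2Z,5R)-2-{2-[(tert-butyldimethylsilyl)oxy]ethyl}-7,7-dimethoxy-5-(prop-1-en-2-yl)hept-2-en-1-ol | C=C(C)[C@H](C/C=C(/CCO[Si](C)(C)C(C)(C)C)CO)CC(OC)OC | intermediate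
13 | tert-butyl{[(2Z,5R)-2-{2-[(tert-butyldimethylsilyl)oxy]ethyl}-7,7-dimethoxy-5-(prop-1-en-2-yl)hept-2-en-1-yl]oxy}diphenylsilane | C=C(C)[C@H](C/C=C(/CCO[Si](C)(C)C(C)(C)C)CO[Si](c1ccccc1)(c1ccccc1)C(C)(C)C)CC(OC)OC | intermediate
14 | (3R,5Z)-6-{[(tert-butyldiphenylsilyl)oxy]methyl}-8-hydroxy-3-(prop-1-en-2-yl)oct-5-enal | C=C(C)[C@H](C/C=C(/CCO)CO[Si](c1ccccc1)(c1ccccc1)C(C)(C)C)CC=O | intermediate
15 | (3R,5Z)-6-{[(tert-butyldiphenylsilyl)oxy]methyl}-8-iodo-3-(prop-1-en-2-yl)oct-5-enal | C=C(C)[C@H](C/C=C(/CCI)CO[Si](c1ccccc1)(c1ccccc1)C(C)(C)C)CC=O | intermediate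
16 | methyl propiolate | C#CC(=O)OC | starting material
17 | [(3-iodo-1-methoxypropa-1,2-dien-1-yl)oxy]trimethylsilane | COC(O[Si](C)(C)C)=C=CI | intermediate
18 | methyl (2Z,3S,5R,7Z)-8-{[(tert-butyldiphenylsilyl)oxy]methyl}-10-iodo-2-(iodomethylidene)-5-(prop-1-en-2-yl)-3-[(trimethylsilyl)oxy]dec-7-enoate | C=C(C)[C@H](C/C=C(/CCI)CO[Si](c1ccccc1)(c1ccccc1)C(C)(C)C)C[C@H](O[Si](C)(C)C)/C(C(=O)OC)=C/I | intermediate
19 | methyl (2Z,3S,5R,7Z)-8-{[(tert-butyldiphenylsilyl)oxy]methyl}-3-hydroxy-10-iodo-2-(iodomethylidene)-5-(prop-1-en-2-yl)dec-7-enoate | C=C(C)[C@H](C/C=C(/CCI)CO[Si](c1ccccc1)(c1ccccc1)C(C)(C)C)C[C@H](O)/C(C(=O)OC)=C/I | intermediate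
20 | (2E,3S,5R,7Z)-8-{[(tert-butyldiphenylsilyl)oxy]methyl}-10-iodo-2-(iodomethylidene)-5-(prop-1-en-2-yl)dec-7-ene-1,3-diol | C=C(C)[C@H](C/C=C(/CCI)CO[Si](c1ccccc1)(c1ccccc1)C(C)(C)C)C[C@H](O)/C(CO)=C/I | intermediate
21 | (R)-4-benzyl-3-propionyloxazolidin-2-one | CCC(=O)N1C(=O)OC[C@H]1Cc1ccccc1 | starting material
22 | acetaldehyde | CC=O | starting material
23 | dibutylboron (Z)-enolate of 21 | C/C=C(/N1C(=O)OC[C@H]1Cc1ccccc1)OB(CCCC)CCCC | intermediate
24 | O-dibutylboryl aldolate of 25 | O=C([C@H](C)[C@H](C)OB(CCCC)CCCC)N1C(=O)OC[C@H]1Cc1ccccc1 | intermediate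
25 | (4R)-4-benzyl-3-[(2R,3S)-3-hydroxy-2-methylbutanoyl]oxazolidin-2-one | O=C([C@H](C)[C@H](C)O)N1C(=O)OC[C@H]1Cc1ccccc1 | intermediate
26 | (4R)-4-benzyl-3-[(2R,3S)-3-[(tert-butyldimethylsilyl)oxy]-2-methylbutanoyl]oxazolidin-2-one | O=C([C@H](C)[C@H](C)O[Si](C)(C)C(C)(C)C)N1C(=O)OC[C@H]1Cc1ccccc1 | intermediate
27 | (2R,3S)-3-[(tert-butyldimethylsilyl)oxy]-2-methylbutanoic acid | OC(=O)[C@H](C)[C@H](C)O[Si](C)(C)C(C)(C)C | intermediate
28 | (2R,3S)-3-[(tert-butyldimethylsilyl)oxy]-2-methylbutanoyl chloride | ClC(=O)[C@H](C)[C@H](C)O[Si](C)(C)C(C)(C)C | intermediate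
29 | (2E,3S,5R,7Z)-8-{[(tert-butyldiphenylsilyl)oxy]methyl}-3-hydroxy-10-iodo-2-(iodomethylidene)-5-(prop-1-en-2-yl)dec-7-en-1-yl (2R,3S)-3-[(tert-butyldimethylsilyl)oxy]-2-methylbutanoate | C=C(C)[C@H](C/C=C(/CCI)CO[Si](c1ccccc1)(c1ccccc1)C(C)(C)C)C[C@H](O)/C(COC(=O)[C@H](C)[C@H](C)O[Si](C)(C)C(C)(C)C)=C/I | intermediate
30 | tigloyl chloride, (E)-2-methylbut-2-enoyl chloride | C/C=C(\C)C(=O)Cl | starting material
31 | (2E,3S,5R,7Z)-8-{[(tert-butyldiphenylsilyl)oxy]methyl}-10-iodo-2-(iodomethylidene)-3-{[(2E)-2-methylbut-2-enoyl]oxy}-5-(prop-1-en-2-yl)dec-7-en-1-yl (2R,3S)-3-[(tert-butyldimethylsilyl)oxy]-2-methylbutanoate | C=C(C)[C@H](C/C=C(/CCI)CO[Si](c1ccccc1)(c1ccccc1)C(C)(C)C)C[C@H](OC(=O)/C(C)=C/C)/C(COC(=O)[C@H](C)[C@H](C)O[Si](C)(C)C(C)(C)C)=C/I | intermediate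
32 | alkylzinc iodide of 31 (C2–ZnI in place of C2–I) | C=C(C)[C@H](C/C=C(/CC[Zn]I)CO[Si](c1ccccc1)(c1ccccc1)C(C)(C)C)C[C@H](OC(=O)/C(C)=C/C)/C(COC(=O)[C@H](C)[C@H](C)O[Si](C)(C)C(C)(C)C)=C/I | intermediate
33 | (7R,9S)-15-[(tert-butyldiphenylsilyl)oxy]-9-(tigloyloxy)germacra-1(10)E,4Z,11(13)-trien-14-yl (2R,3S)-3-[(tert-butyldimethylsilyl)oxy]-2-methylbutanoate (ten-membered ring; at C4=C5, C3 and C6 are trans and C15 is cis to C6) | C=C(C)[C@H]1C[C@H](OC(=O)/C(C)=C/C)/C(COC(=O)[C@H](C)[C@H](C)O[Si](C)(C)C(C)(C)C)=C/CC/C(CO[Si](c2ccccc2)(c2ccccc2)C(C)(C)C)=C/C1 | intermediate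
34 | (7R,9S)-15-hydroxy-9-(tigloyloxy)germacra-1(10)E,4Z,11(13)-trien-14-yl (2R,3S)-3-hydroxy-2-methylbutanoate | C=C(C)[C@H]1C[C@H](OC(=O)/C(C)=C/C)/C(COC(=O)[C@H](C)[C@H](C)O)=C/CC/C(CO)=C/C1 | intermediate
35 | (4S,5R,7S,9S)-4,5-epoxy-15-hydroxy-9-(tigloyloxy)germacra-1(10)E,11(13)-dien-14-yl (2R,3S)-3-hydroxy-2-methylbutanoate (trans-epoxide) | C=C(C)[C@H]1C[C@H](OC(=O)/C(C)=C/C)/C(COC(=O)[C@H](C)[C@H](C)O)=C/CC[C@@]2(CO)O[C@@H]2C1 | intermediate
36 | (4S,5R,7S,9S)-12-chloro-4,5-epoxy-15-hydroxy-9-(tigloyloxy)germacra-1(10)E,11(13)-dien-14-yl (2R,3S)-3-hydroxy-2-methylbutanoate | C=C(CCl)[C@H]1C[C@H](OC(=O)/C(C)=C/C)/C(COC(=O)[C@H](C)[C@H](C)O)=C/CC[C@@]2(CO)O[C@@H]2C1 | intermediate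
37 | CNP0316239.1, (4S,5R,7S,9S)-12-acetoxy-4,5-epoxy-15-hydroxy-9-(tigloyloxy)germacra-1(10)E,11(13)-dien-14-yl (2R,3S)-3-hydroxy-2-methylbutanoate | C=C(COC(C)=O)[C@H]1C[C@H](OC(=O)/C(C)=C/C)/C(COC(=O)[C@H](C)[C@H](C)O)=C/CC[C@@]2(CO)O[C@@H]2C1 | target

Total step count: 22. Longest linear sequence: 18 steps from (S)-carvone (steps 1–4, 6–12, 16–22).

Steps most likely to fail

Step 18. Protonolysis of the alkylzinc or intermolecular coupling may outrun ring closure because of transannular strain in the eleven-membered palladacycle, and palladium may ionise an allylic ester. The fallback changes the C2 partner from a nucleophile to an electrophile and sets out from 31. Trimethylamine N-oxide in DMSO should oxidise the primary iodide to the C2 aldehyde F1. CrCl2 with catalytic NiCl2 in DMSO/THF at high dilution (Nozaki–Hiyama–Kishi reaction) closes the same C1–C2 bond and gives the macrocyclic C2 carbinol F2 as an epimer mixture. 1,1'-Thiocarbonyldiimidazole with DMAP gives the O-(imidazol-1-ylthiocarbonyl) derivative F3. Bu3SnH and AIBN in toluene at 80 °C (Barton–McCombie deoxygenation) then remove the oxygen, hydrogen transfer to the less hindered C2 terminus of the allyl radical being expected to return the route to 33.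

Step 11. The catalyst may discriminate poorly between the faces of this β-branched aliphatic aldehyde, or the Z geometry may erode. The fallback separates C–C bond formation from stereocontrol and sets out from 15. MgI2 and 16 in CH2Cl2 at 0 °C (uncatalysed iodo-aldol reaction) give the C9-epimeric carbinol mixture F4. Dess–Martin periodinane oxidises it to the β-iodo enone ester F5. Corey–Bakshi–Shibata reduction with (R)-2-methyl-CBS-oxazaborolidine and catecholborane at −78 °C, the alkenyl group acting as the large substituent, should give the 9S alcohol and come back at 19.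

Step 21. Hypochlorite may oxidise the free C15 and C3' hydroxyls or chlorinate another site in competition with the ene-type chlorination of the isopropenyl group. The fallback masks the hydroxyls first and sets out from 35. TESOTf and 2,6-lutidine give the bis(triethylsilyl) ether F6. NaOCl with CeCl3·7H2O then gives the allylic chloride F7, and CsOAc in DMF the acetate F8. HF·pyridine removes both TES groups and comes back at 37.

Further compounds
F1 | step 18 | C2 aldehyde of 31, (2E,3S,5R,7Z)-8-{[(tert-butyldiphenylsilyl)oxy]methyl}-2-(iodomethylidene)-10-oxo-5-(prop-1-en-2-yl)-3-(tigloyloxy)dec-7-en-1-yl (2R,3S)-3-[(tert-butyldimethylsilyl)oxy]-2-methylbutanoate | C=C(C)[C@H](C/C=C(/CC=O)CO[Si](c1ccccc1)(c1ccccc1)C(C)(C)C)C[C@H](OC(=O)/C(C)=C/C)/C(COC(=O)[C@H](C)[C@H](C)O[Si](C)(C)C(C)(C)C)=C/I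
F2 | step 18 | 2-hydroxy derivative of 33 (macrocyclic C2 carbinol, epimer mixture at C2) | C=C(C)[C@H]1C[C@H](OC(=O)/C(C)=C/C)/C(COC(=O)[C@H](C)[C@H](C)O[Si](C)(C)C(C)(C)C)=C/C(O)C/C(CO[Si](c2ccccc2)(c2ccccc2)C(C)(C)C)=C/C1
F3 | step 18 | O-(imidazol-1-ylthiocarbonyl) derivative of F2 | C=C(C)[C@H]1C[C@H](OC(=O)/C(C)=C/C)/C(COC(=O)[C@H](C)[C@H](C)O[Si](C)(C)C(C)(C)C)=C/C(OC(=S)n2ccnc2)C/C(CO[Si](c2ccccc2)(c2ccccc2)C(C)(C)C)=C/C1
F4 | step 11 | C9-epimeric mixture of 19, methyl (2Z,5R,7Z)-8-{[(tert-butyldiphenylsilyl)oxy]methyl}-3-hydroxy-10-iodo-2-(iodomethylidene)-5-(prop-1-en-2-yl)dec-7-enoate | C=C(C)[C@H](C/C=C(/CCI)CO[Si](c1ccccc1)(c1ccccc1)C(C)(C)C)CC(O)/C(C(=O)OC)=C/I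
F5 | step 11 | methyl (2Z,5R,7Z)-8-{[(tert-butyldiphenylsilyl)oxy]methyl}-10-iodo-2-(iodomethylidene)-3-oxo-5-(prop-1-en-2-yl)dec-7-enoate | C=C(C)[C@H](C/C=C(/CCI)CO[Si](c1ccccc1)(c1ccccc1)C(C)(C)C)CC(=O)/C(C(=O)OC)=C/I
F6 | step 21 | 15,3'-bis(triethylsilyl) ether of 35 | C=C(C)[C@H]1C[C@H](OC(=O)/C(C)=C/C)/C(COC(=O)[C@H](C)[C@H](C)O[Si](CC)(CC)CC)=C/CC[C@@]2(CO[Si](CC)(CC)CC)O[C@@H]2C1
F7 | step 21 | 15,3'-bis(triethylsilyl) ether of 36 (12-chloride) | C=C(CCl)[C@H]1C[C@H](OC(=O)/C(C)=C/C)/C(COC(=O)[C@H](C)[C@H](C)O[Si](CC)(CC)CC)=C/CC[C@@]2(CO[Si](CC)(CC)CC)O[C@@H]2C1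
F8 | step 21 | 15,3'-bis(triethylsilyl) ether of 37 (12-acetate) | C=C(COC(C)=O)[C@H]1C[C@H](OC(=O)/C(C)=C/C)/C(COC(=O)[C@H](C)[C@H](C)O[Si](CC)(CC)CC)=C/CC[C@@]2(CO[Si](CC)(CC)CC)O[C@@H]2C1
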